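Assumption: atom labels follow neolignan usage (ring A = 3,4,5-trimethoxyphenyl, C7 = its benzylic carbinol carbon, C8 = the ether-bearing carbon, C9 = the methyl group, ring B = the guaiacyl ring whose C4' carries the ether oxygen; TBS = tert-butyldimethylsilyl), and the aryloxyacetyl imide 8 is taken to follow the sense of induction known for simple N-acyl oxazolidinones under magnesium halide catalysis.

Compound numbers are those of the steps and of the compound list after them.

## Analysis of the target

The target is an acyclic 8-O-4' neolignan: ring A carries the three-carbon chain C7–C8–C9, and the oxygen on C8 is bound to C4' of ring B, which bears a 3-hydroxypropyl chain para to that ether. No ring has to be built, so the problem is the open-chain pair of adjacent stereocentres, C7 (S, secondary benzylic alcohol) and C8 (R, aryl alkyl ether carrying the methyl C9). Their relation is erythro: hydroxyl and aryloxy group lie anti when the chain C9–C8–C7–C1 (ring A) is drawn zigzag. Sensitive points are the benzylic C7–OH on an electron-rich arene (it ionises under acid, with epimerisation or loss of water), the aryloxy group at C8 (it can be eliminated from carbonyl precursors under base) and the two hydroxyls of different kind. The difficulty is acyclic stereocontrol: C8 carries only methyl, hydrogen and aryloxy, so additions controlled by C8 alone discriminate poorly, and the erythro series is the one that neither syn-dihydroxylation of an E-alkene nor a chair-type syn aldol delivers. The strategy rests on one feature: C7(OH)–C8(OAr)–C9 is a 3-hydroxy-2-aryloxy carbonyl pattern once C9 is regarded as a fully reduced carboxyl carbon. The C7–C8 bond is then an aldol bond between an aryloxyacetyl unit (ring B side) and the ring A aldehyde.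

## Retrosynthetic reasoning

**16 back to 15.** The primary hydroxyl of the propyl chain is carried as its TBS ether, so 16 comes from 15 by desilylation. The mask is needed because a second primary hydroxyl appears at C9 on the way and must be removed selectively. A fluoride-labile group is chosen so that the acid-sensitive C7–OH never meets acid at the end.

**15 back to 14 and 13.** The C9–H bond is cut: the methyl group is traced to the primary sulfonate 14 (hydride displacement), and 14 to the diol 13 (sulfonylation of the primary hydroxyl). Nothing at C7 or C8 is touched. What is gained is a C9 carbinol that can be traced further to a carboxyl carbon. The forward steps have to distinguish the primary C9–OH from the secondary benzylic C7–OH, and hydride must arrive at C9 faster than the C7 alkoxide can close an oxetane.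

**13 back to 12.** The C9 carbinol is the reduced form of the imide carbonyl of 12. Reductive cleavage removes the auxiliary and returns 6 for reuse.

**12 back to 8 and 9 (key disconnection).** The C7–C8 bond is cut. It is the only bond whose formation creates both stereocentres at once, and it divides the molecule into the commercial, non-enolisable ring A aldehyde 9 and the imide 8, which holds all of ring B. Cutting the C8–O bond or the C7–aryl bond would leave one centre to be set under the influence of the other. The forward reaction must be an anti aldol with one enolate face selected. A chair-type boron aldol of the Z-enolate would give the syn (threo) series. The magnesium-chelated enolate 10, trapped after addition as the silyl ether 11, reacts with aromatic aldehydes through a boat and gives the anti (erythro) series.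

**8 back to 5 and 6.** The N–acyl bond is cut. Acid 5 is activated as the mixed anhydride 7 and transferred to the auxiliary 6; no stereocentre is affected.

**5 back to 4, 3, 1 and 2.** Acid 5 is the hydrolysis product of ester 4, 4 the silyl ether of 3, and 3 arises by cutting the O–CH2 bond to phenol 1 and bromo ester 2. The phenol is alkylated before silylation, so the two hydroxyls of 1 are told apart by acidity and silylation meets only one free hydroxyl.

## Alternatives that were turned down

**Alternative 1: enzymatic hydroxylation at C7.**
- Disconnection: the C7–O bond of the benzylic hydroxyl, made last on a 7-deoxy precursor.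
- Forward key step: phenol A2 (7-deoxy, free 4-hydroxyl on ring A, C8 already R) is oxidised by a flavin-dependent 4-alkylphenol oxidase of the vanillyl alcohol oxidase type. Hydride leaves C7 to give the quinone methide A3, and enzyme-guided hydration of A3 gives A1, the 4-O-demethyl target. Methylation of the phenol of A1 would finish the synthesis.
- For it: no auxiliary, no detour through a C9 carbinol, no protecting group at C7, an aerobic oxidation in water, and a catalyst pocket that could in principle dictate C7 independently of C8.
- Against it: these oxidases are shaped for small para-alkylphenols, whereas A2 has two ortho-methoxy groups and a bulky aryloxy group on the carbon next to the reacting one, so binding and turnover are doubtful. A3 has a hydrogen at C8 and can tautomerise toward C8, with loss of that stereocentre and, after hydrolysis, of ring B. The new carbinol of A1 can be oxidised further. The facial sense of hydration next to an existing C8 centre cannot be argued from structure. The final methylation must also pick the phenol among three hydroxyls.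
- Comparison: after the precursor it is shorter than the chosen route. The chosen route offers instead an outcome that follows from a defined transition state, with both centres set in one step by ordinary reagents.

**Alternative 2: late aryl ether bond by palladium C–O coupling.**
- Disconnection: the O–C4' aryl ether bond.
- Forward key step: the secondary alcohol A5 (erythro 1-arylpropane-1,2-diol, C7–OH as methoxymethyl ether, C8–OH free) is coupled with bromoarene A6 (ring B with the silylated propyl chain) by a palladium catalyst carrying a bulky di-tert-butyl biarylphosphine with a carbonate base, to give A4. Removal of both protecting groups follows.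
- For it: convergent; the C8–O bond of A5 is not broken, so its configuration should carry through; both centres come from established diol chemistry; ring B can be varied late.
- Against it: the palladium alkoxide from A5 has a β-hydrogen at C8, and β-hydride elimination (oxidising the alcohol, reducing the aryl halide) competes with C–O reductive elimination. That elimination is slow for the electron-rich, ortho-methoxy-substituted aryl group of A6 and a hindered secondary alkoxide. A5 is itself not trivial: the erythro relation is not what syn-dihydroxylation of an E-alkene gives, and its two secondary hydroxyls must be differentiated. The methoxymethyl ether must finally be removed with acid at the cation-prone benzylic position.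
- Comparison: it is stronger on convergence and modularity. The chosen route places its one uncertain step early, on inexpensive material, and needs no acid at the end.

**Alternative 3: Felkin-controlled aryl addition to an aryloxy aldehyde.**
- Disconnection: the bond from C7 to C1 of ring A.
- Forward key step: the aryltitanium reagent A9 (3,4,5-trimethoxyphenyltitanium triisopropoxide, generated by transmetalation) adds to the (R)-2-aryloxypropanal A8 to give A7, the same silyl ether that the chosen route reaches as 15.
- For it: it is the shortest approach. C8 and C9 come from a chiral-pool 2-hydroxypropanoate by ether formation with inversion, no deoxygenation is needed, and the polar Felkin–Anh model (aryloxy group anti to the incoming aryl) predicts the erythro product for a weakly Lewis-acidic, non-chelating titanium reagent.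
- Against it: A8 has an acidic hydrogen at C8 between the formyl and aryloxy groups, so this centre is at risk during preparation, storage and reaction with a basic organometallic. The 1,2-induction rests on telling methyl from hydrogen and is expected to be moderate. The ortho-methoxy group of ring B offers a chelation site that would favour the threo isomer. The C7 epimers of A7 would have to be separated as non-crystalline ethers.
- Comparison: it beats the chosen route by about three steps. The chosen route offers reagent control of both centres, imide diastereomers that can be purified before the auxiliary is removed, and no epimerisable aldehyde.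

Key step: step 5

## Route

Step 1
Reactants: 1 dihydroconiferyl alcohol [4-(3-hydroxypropyl)-2-methoxyphenol]; 2 ethyl bromoacetate
Product: 3 ethyl 2-[4-(3-hydroxypropyl)-2-methoxyphenoxy]acetate
Conditions: K2CO3, acetone, reflux
Reagents that add atoms: none
Why: Williamson ether synthesis; K2CO3 deprotonates only the phenol (pKa about 10) and the phenoxide displaces bromide from the activated α-bromo ester by SN2, while the aliphatic hydroxyl stays neutral and unreactive.

Step 2
Reactants: 3 ethyl 2-[4-(3-hydroxypropyl)-2-methoxyphenoxy]acetate
Product: 4 ethyl 2-{4-[3-(tert-butyldimethylsilyloxy)propyl]-2-methoxyphenoxy}acetate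
Conditions: TBSCl, imidazole, CH2Cl2, 0 °C to rt
Reagents that add atoms: tert-butyldimethylsilyl chloride, CC(C)(C)[Si](C)(C)Cl
Why: Standard imidazole-promoted silylation of a primary alcohol; the phenol is already alkylated, so no other hydroxyl competes, and the ester is inert.

Step 3
Reactants: 4 ethyl 2-{4-[3-(tert-butyldimethylsilyloxy)propyl]-2-methoxyphenoxy}acetate
Product: 5 2-{4-[3-(tert-butyldimethylsilyloxy)propyl]-2-methoxyphenoxy}acetic acid
Conditions: LiOH·H2O, THF/H2O 3:1, 0 °C to rt; then 1 M HCl to pH 3–4, 0 °C
Reagents that add atoms: lithium hydroxide, [Li+].[OH-] (the hydroxide oxygen becomes a carboxyl oxygen)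
Why: Saponification of an ester activated by the α-aryloxy group should be fast at or below room temperature; the silyl ether is stable to hydroxide and to brief cold acidification.

Step 4
Reactants: 5 2-{4-[3-(tert-butyldimethylsilyloxy)propyl]-2-methoxyphenoxy}acetic acid; 6 (R)-4-benzyloxazolidin-2-one
Product: 8 (R)-4-benzyl-3-(2-{4-[3-(tert-butyldimethylsilyloxy)propyl]-2-methoxyphenoxy}acetyl)oxazolidin-2-one, via mixed pivalic anhydride 7 (not isolated)
Conditions: t-BuCOCl, Et3N, THF, −20 °C; then LiCl, 6, −20 °C to rt
Reagents that add atoms: pivaloyl chloride, CC(C)(C)C(Cl)=O (its acyl group sits in intermediate 7 only and leaves as pivalate)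
Why: N-acylation of an oxazolidinone through a mixed pivalic anhydride under LiCl/Et3N activation; the auxiliary attacks the unhindered, α-oxygen-activated carbonyl of 7 and not the tert-butyl-shielded one, and its C4 stereocentre is not involved.

Step 5
Reactants: 8 (R)-4-benzyl-3-(2-{4-[3-(tert-butyldimethylsilyloxy)propyl]-2-methoxyphenoxy}acetyl)oxazolidin-2-one; 9 3,4,5-trimethoxybenzaldehyde
Product: 12 (R)-4-benzyl-3-[(2S,3S)-2-{4-[3-(tert-butyldimethylsilyloxy)propyl]-2-methoxyphenoxy}-3-hydroxy-3-(3,4,5-trimethoxyphenyl)propanoyl]oxazolidin-2-one, via chloromagnesium Z-enolate 10 (not isolated), via C7 trimethylsilyl ether 11 (not isolated)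
Conditions: 9 (1.2 equiv), MgCl2 (0.2 equiv), Et3N (2 equiv), Me3SiCl (1.5 equiv), EtOAc, 23 °C; then THF/1 M HCl 5:1, 0 °C
Reagents that add atoms: chlorotrimethylsilane, C[Si](C)(C)Cl (silyl group in intermediate 11 only); magnesium dichloride, [Mg+2].[Cl-].[Cl-] (in intermediate 10 only); product 12 holds only atoms of 8 and 9
Why: This is the magnesium halide-catalysed direct anti aldol of an N-acyl oxazolidinone with a non-enolisable aromatic aldehyde, the closest known reaction type, supported by anti glycolate aldols of chelated chlorotitanium enolates. MgCl2 binds both imide carbonyls of 8, so Et3N can remove the α-proton, already acidified by the aryloxy group, to give the chelated Z-enolate 10 with the aryloxy group cis to the enolate oxygen (the E isomer would suffer allylic strain against the ring). Aldehyde 9 coordinates to the same magnesium and the C7–C8 bond forms through a boat-shaped six-membered transition state; Me3SiCl then silylates the magnesium aldolate to 11, which frees MgCl2 for the next turnover and shuts off retro-aldol and equilibration. No ring is closed. C8 is controlled by the (R)-benzyl group of the auxiliary, which shields one face of the rigid chelated enolate so that 9 adds to the opposite face (2S in 12, which is 8R once C9 is methyl). C7 is controlled by the boat geometry relative to the Z-enolate, which places the new oxygen anti to the aryloxy group (3S in 12, 7S in the target). The step needs anti over syn selectivity and one enolate face; two-point chelation fixes enolate geometry and face, and the lack of α-hydrogens in 9 excludes self-condensation. The cold dilute acid work-up should cleave the labile secondary trimethylsilyl ether of 11 while the primary TBS ether, far more stable to acid, is kept.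

Step 6
Reactants: 12 (R)-4-benzyl-3-[(2S,3S)-2-{4-[3-(tert-butyldimethylsilyloxy)propyl]-2-methoxyphenoxy}-3-hydroxy-3-(3,4,5-trimethoxyphenyl)propanoyl]oxazolidin-2-one
Product: 13 (1S,2R)-2-{4-[3-(tert-butyldimethylsilyloxy)propyl]-2-methoxyphenoxy}-1-(3,4,5-trimethoxyphenyl)propane-1,3-diol
Conditions: LiBH4, H2O (1 equiv), THF, 0 °C
Reagents that add atoms: none
Why: Reductive cleavage of an N-acyl oxazolidinone; the lithium-activated exocyclic carbonyl is reduced through the aldehyde to the primary alcohol and auxiliary 6 is released for recovery, while the weakly basic hydride leaves C7 and C8 untouched and the ethers are inert.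

Step 7
Reactants: 13 (1S,2R)-2-{4-[3-(tert-butyldimethylsilyloxy)propyl]-2-methoxyphenoxy}-1-(3,4,5-trimethoxyphenyl)propane-1,3-diol
Product: 14 (2R,3S)-2-{4-[3-(tert-butyldimethylsilyloxy)propyl]-2-methoxyphenoxy}-3-hydroxy-3-(3,4,5-trimethoxyphenyl)propyl 4-methylbenzenesulfonate
Conditions: TsCl (1.1 equiv), pyridine, CH2Cl2, 0 °C
Reagents that add atoms: p-toluenesulfonyl chloride, Cc1ccc(cc1)S(Cl)(=O)=O
Why: Selective sulfonylation; the unhindered primary C9–OH should react much faster than the secondary benzylic C7–OH, which is flanked by ring A and the branched C8, and low temperature with a slight excess of TsCl limits double sulfonylation.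

Step 8
Reactants: 14 (2R,3S)-2-{4-[3-(tert-butyldimethylsilyloxy)propyl]-2-methoxyphenoxy}-3-hydroxy-3-(3,4,5-trimethoxyphenyl)propyl 4-methylbenzenesulfonate
Product: 15 (1S,2R)-2-{4-[3-(tert-butyldimethylsilyloxy)propyl]-2-methoxyphenoxy}-1-(3,4,5-trimethoxyphenyl)propan-1-ol
Conditions: LiBHEt3 (3 equiv), THF, 0 °C to rt
Reagents that add atoms: none
Why: SN2 hydride displacement of a primary sulfonate by a highly nucleophilic borohydride; one equivalent is consumed by the C7–OH, the substitution occurs at C9 only so C7 and C8 keep their configuration, and silyl and aryl ethers are not attacked at this temperature.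

Step 9
Reactants: 15 (1S,2R)-2-{4-[3-(tert-butyldimethylsilyloxy)propyl]-2-methoxyphenoxy}-1-(3,4,5-trimethoxyphenyl)propan-1-ol
Product: 16 (1S,2R)-2-[4-(3-hydroxypropyl)-2-methoxyphenoxy]-1-(3,4,5-trimethoxyphenyl)propan-1-ol [(7S,8R), the target]
Conditions: Bu4NF, THF, 0 °C to rt
Reagents that add atoms: none
Why: Fluoride-induced desilylation driven by the strength of the Si–F bond; the near-neutral conditions spare the acid-sensitive benzylic alcohol and the aryl ethers, and no stereocentre is involved.

## Compound list

1 | dihydroconiferyl alcohol [4-(3-hydroxypropyl)-2-methoxyphenol] | COc1cc(CCCO)ccc1O | starting material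
2 | ethyl bromoacetate | CCOC(=O)CBr | starting material
3 | ethyl 2-[4-(3-hydroxypropyl)-2-methoxyphenoxy]acetate | CCOC(=O)COc1ccc(CCCO)cc1OC | intermediate
4 | ethyl 2-{4-[3-(tert-butyldimethylsilyloxy)propyl]-2-methoxyphenoxy}acetate | CCOC(=O)COc1ccc(CCCO[Si](C)(C)C(C)(C)C)cc1OC | intermediate
5 | 2-{4-[3-(tert-butyldimethylsilyloxy)propyl]-2-methoxyphenoxy}acetic acid | OC(=O)COc1ccc(CCCO[Si](C)(C)C(C)(C)C)cc1OC | intermediate
6 | (R)-4-benzyloxazolidin-2-one | O=C1N[C@H](Cc2ccccc2)CO1 | starting material
7 | mixed pivalic anhydride of acid 5 (formed in the flask) | CC(C)(C)C(=O)OC(=O)COc1ccc(CCCO[Si](C)(C)C(C)(C)C)cc1OC | intermediate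
8 | (R)-4-benzyl-3-(2-{4-[3-(tert-butyldimethylsilyloxy)propyl]-2-methoxyphenoxy}acetyl)oxazolidin-2-one | COc1cc(CCCO[Si](C)(C)C(C)(C)C)ccc1OCC(=O)N1[C@H](Cc2ccccc2)COC1=O | intermediate
9 | 3,4,5-trimethoxybenzaldehyde | COc1cc(C=O)cc(OC)c1OC | starting material
10 | chloromagnesium Z-enolate of 8, aryloxy group cis to the enolate oxygen, magnesium bridging enolate and ring carbonyl oxygens (formed in the flask) | COc1cc(CCCO[Si](C)(C)C(C)(C)C)ccc1O/C=C(\O[Mg]Cl)N1[C@H](Cc2ccccc2)COC1=O | intermediate
11 | (R)-4-benzyl-3-[(2S,3S)-2-{4-[3-(tert-butyldimethylsilyloxy)propyl]-2-methoxyphenoxy}-3-(3,4,5-trimethoxyphenyl)-3-(trimethylsilyloxy)propanoyl]oxazolidin-2-one (formed in the flask) | COc1cc(CCCO[Si](C)(C)C(C)(C)C)ccc1O[C@H](C(=O)N1[C@H](Cc2ccccc2)COC1=O)[C@@H](O[Si](C)(C)C)c1cc(OC)c(OC)c(OC)c1 | intermediate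
12 | (R)-4-benzyl-3-[(2S,3S)-2-{4-[3-(tert-butyldimethylsilyloxy)propyl]-2-methoxyphenoxy}-3-hydroxy-3-(3,4,5-trimethoxyphenyl)propanoyl]oxazolidin-2-one | COc1cc(CCCO[Si](C)(C)C(C)(C)C)ccc1O[C@H](C(=O)N1[C@H](Cc2ccccc2)COC1=O)[C@@H](O)c1cc(OC)c(OC)c(OC)c1 | intermediate
13 | (1S,2R)-2-{4-[3-(tert-butyldimethylsilyloxy)propyl]-2-methoxyphenoxy}-1-(3,4,5-trimethoxyphenyl)propane-1,3-diol | COc1cc(CCCO[Si](C)(C)C(C)(C)C)ccc1O[C@H](CO)[C@@H](O)c1cc(OC)c(OC)c(OC)c1 | intermediate
14 | (2R,3S)-2-{4-[3-(tert-butyldimethylsilyloxy)propyl]-2-methoxyphenoxy}-3-hydroxy-3-(3,4,5-trimethoxyphenyl)propyl 4-methylbenzenesulfonate | COc1cc(CCCO[Si](C)(C)C(C)(C)C)ccc1O[C@H](COS(=O)(=O)c2ccc(C)cc2)[C@@H](O)c1cc(OC)c(OC)c(OC)c1 | intermediate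
15 | (1S,2R)-2-{4-[3-(tert-butyldimethylsilyloxy)propyl]-2-methoxyphenoxy}-1-(3,4,5-trimethoxyphenyl)propan-1-ol | COc1cc(CCCO[Si](C)(C)C(C)(C)C)ccc1O[C@H](C)[C@@H](O)c1cc(OC)c(OC)c(OC)c1 | intermediate
16 | (1S,2R)-2-[4-(3-hydroxypropyl)-2-methoxyphenoxy]-1-(3,4,5-trimethoxyphenyl)propan-1-ol, (7S,8R) | COc1cc(CCCO)ccc1O[C@H](C)[C@@H](O)c1cc(OC)c(OC)c(OC)c1 | target

## Step count and least certain steps

Total step count: 9. Longest linear sequence: 9 steps (1 to 16); 2, 6 and 9 enter as purchased materials. Both stereocentres are set in step 5, and no later step breaks a bond at C7 or C8.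

**Step 5 (key step).**
- What may go wrong: erosion of anti selectivity or of facial control, because the aryloxy oxygen and the neighbouring methoxy group of ring B offer magnesium other chelation modes than the two imide carbonyls. Base-mediated epimerisation at the acidic C8 position may occur before silylation is complete. Turnover may be slow with an aldehyde of modest electrophilicity. Part of the primary silyl ether may be lost if the acid work-up is prolonged.
- Fallback (sets out from 5, returns at 15): acid 5 is coupled as in step 4 with the enantiomeric auxiliary (S)-4-benzyloxazolidin-2-one to give (S)-4-benzyl-3-(2-{4-[3-(tert-butyldimethylsilyloxy)propyl]-2-methoxyphenoxy}acetyl)oxazolidin-2-one F1. Its dibutylboron Z-enolate (Bu2BOTf, i-Pr2NEt, CH2Cl2, −78 to 0 °C) adds to 9 through a closed chair (Zimmerman–Traxler) transition state, a dependable process for alkoxy- and aryloxyacetyl imides. It should give the syn adduct (S)-4-benzyl-3-[(2S,3R)-2-{4-[3-(tert-butyldimethylsilyloxy)propyl]-2-methoxyphenoxy}-3-hydroxy-3-(3,4,5-trimethoxyphenyl)propanoyl]oxazolidin-2-one F2, with C8 as in the target and C7 inverted. The conditions of steps 6 to 8 then give the threo diol (1R,2R)-2-{4-[3-(tert-butyldimethylsilyloxy)propyl]-2-methoxyphenoxy}-1-(3,4,5-trimethoxyphenyl)propane-1,3-diol F3, its primary tosylate F4 and the threo silyl ether (1R,2R)-2-{4-[3-(tert-butyldimethylsilyloxy)propyl]-2-methoxyphenoxy}-1-(3,4,5-trimethoxyphenyl)propan-1-ol F5. Dess–Martin oxidation of F5 (NaHCO3-buffered) gives the ketone (R)-2-{4-[3-(tert-butyldimethylsilyloxy)propyl]-2-methoxyphenoxy}-1-(3,4,5-trimethoxyphenyl)propan-1-one F6. Reduction of F6 with Zn(BH4)2 in Et2O at low temperature, under chelation between the ketone oxygen and the aryloxy oxygen, should deliver hydride to the face that gives the erythro alcohol 15. The same oxidation–reduction pair would also converge a C7-epimer mixture from step 5.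

**Step 8.**
- What may go wrong: after deprotonation of the C7–OH, intramolecular attack of the alkoxide on C9 (oxetane closure) may compete with hydride delivery; S–O cleavage back to the diol is also possible.
- Fallback (sets out from 14, returns at 16): the C7–OH of 14 is silylated (Et3SiOTf, 2,6-lutidine, CH2Cl2, −78 °C) to the triethylsilyl ether (2R,3S)-2-{4-[3-(tert-butyldimethylsilyloxy)propyl]-2-methoxyphenoxy}-3-(triethylsilyloxy)-3-(3,4,5-trimethoxyphenyl)propyl 4-methylbenzenesulfonate F7. With no alkoxide available, LiBHEt3 can only displace the sulfonate and gives the bis-silyl ether of the target F8. Bu4NF as in step 9 then removes both silyl groups and gives 16.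

**Step 6.**
- What may go wrong: hydride attack at the ring carbonyl of the hindered imide (opening of the auxiliary instead of its release), or retro-aldol of the β-hydroxy imide under the basic borohydride conditions.
- Fallback (sets out from 12, returns at 13): LiOH/H2O2 in THF/H2O at 0 °C, where hydroperoxide attacks the exocyclic carbonyl selectively even in hindered imides, gives (2S,3S)-2-{4-[3-(tert-butyldimethylsilyloxy)propyl]-2-methoxyphenoxy}-3-hydroxy-3-(3,4,5-trimethoxyphenyl)propanoic acid F9 and free 6. BH3·SMe2 in THF then reduces the carboxylic acid to the primary alcohol 13 without touching the ethers.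

**Step 7.**
- What may go wrong: incomplete discrimination of the two hydroxyls (sulfonylation at C7 or at both positions), or displacement of the new sulfonate by chloride.
- Fallback (sets out from 13, returns at 15): PPh3, I2 and imidazole (CH2Cl2, 0 °C) convert only the primary hydroxyl into the iodide (1S,2S)-2-{4-[3-(tert-butyldimethylsilyloxy)propyl]-2-methoxyphenoxy}-3-iodo-1-(3,4,5-trimethoxyphenyl)propan-1-ol F10. Radical deiodination with Bu3SnH and catalytic azobisisobutyronitrile in toluene at 80 °C gives 15, bypassing both the sulfonate and the hydride step.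

## Further compounds

F1 | step 5 | (S)-4-benzyl-3-(2-{4-[3-(tert-butyldimethylsilyloxy)propyl]-2-methoxyphenoxy}acetyl)oxazolidin-2-one | COc1cc(CCCO[Si](C)(C)C(C)(C)C)ccc1OCC(=O)N1[C@@H](Cc2ccccc2)COC1=O
F2 | step 5 | (S)-4-benzyl-3-[(2S,3R)-2-{4-[3-(tert-butyldimethylsilyloxy)propyl]-2-methoxyphenoxy}-3-hydroxy-3-(3,4,5-trimethoxyphenyl)propanoyl]oxazolidin-2-one | COc1cc(CCCO[Si](C)(C)C(C)(C)C)ccc1O[C@H](C(=O)N1[C@@H](Cc2ccccc2)COC1=O)[C@H](O)c1cc(OC)c(OC)c(OC)c1
F3 | step 5 | (1R,2R)-2-{4-[3-(tert-butyldimethylsilyloxy)propyl]-2-methoxyphenoxy}-1-(3,4,5-trimethoxyphenyl)propane-1,3-diol | COc1cc(CCCO[Si](C)(C)C(C)(C)C)ccc1O[C@H](CO)[C@H](O)c1cc(OC)c(OC)c(OC)c1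
F4 | step 5 | (2R,3R)-2-{4-[3-(tert-butyldimethylsilyloxy)propyl]-2-methoxyphenoxy}-3-hydroxy-3-(3,4,5-trimethoxyphenyl)propyl 4-methylbenzenesulfonate | COc1cc(CCCO[Si](C)(C)C(C)(C)C)ccc1O[C@H](COS(=O)(=O)c2ccc(C)cc2)[C@H](O)c1cc(OC)c(OC)c(OC)c1
F5 | step 5 | (1R,2R)-2-{4-[3-(tert-butyldimethylsilyloxy)propyl]-2-methoxyphenoxy}-1-(3,4,5-trimethoxyphenyl)propan-1-ol | COc1cc(CCCO[Si](C)(C)C(C)(C)C)ccc1O[C@H](C)[C@H](O)c1cc(OC)c(OC)c(OC)c1
F6 | step 5 | (R)-2-{4-[3-(tert-butyldimethylsilyloxy)propyl]-2-methoxyphenoxy}-1-(3,4,5-trimethoxyphenyl)propan-1-one | COc1cc(CCCO[Si](C)(C)C(C)(C)C)ccc1O[C@H](C)C(=O)c1cc(OC)c(OC)c(OC)c1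
F7 | step 8 | (2R,3S)-2-{4-[3-(tert-butyldimethylsilyloxy)propyl]-2-methoxyphenoxy}-3-(triethylsilyloxy)-3-(3,4,5-trimethoxyphenyl)propyl 4-methylbenzenesulfonate | COc1cc(CCCO[Si](C)(C)C(C)(C)C)ccc1O[C@H](COS(=O)(=O)c2ccc(C)cc2)[C@@H](O[Si](CC)(CC)CC)c1cc(OC)c(OC)c(OC)c1
F8 | step 8 | tert-butyl{3-[3-methoxy-4-({(1S,2R)-1-(triethylsilyloxy)-1-(3,4,5-trimethoxyphenyl)propan-2-yl}oxy)phenyl]propoxy}dimethylsilane | COc1cc(CCCO[Si](C)(C)C(C)(C)C)ccc1O[C@H](C)[C@@H](O[Si](CC)(CC)CC)c1cc(OC)c(OC)c(OC)c1
F9 | step 6 | (2S,3S)-2-{4-[3-(tert-butyldimethylsilyloxy)propyl]-2-methoxyphenoxy}-3-hydroxy-3-(3,4,5-trimethoxyphenyl)propanoic acid | COc1cc(CCCO[Si](C)(C)C(C)(C)C)ccc1O[C@H](C(O)=O)[C@@H](O)c1cc(OC)c(OC)c(OC)c1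
F10 | step 7 | (1S,2S)-2-{4-[3-(tert-butyldimethylsilyloxy)propyl]-2-methoxyphenoxy}-3-iodo-1-(3,4,5-trimethoxyphenyl)propan-1-ol | COc1cc(CCCO[Si](C)(C)C(C)(C)C)ccc1O[C@H](CI)[C@@H](O)c1cc(OC)c(OC)c(OC)c1
A1 | alternative 1 | (1S,2R)-1-(4-hydroxy-3,5-dimethoxyphenyl)-2-[4-(3-hydroxypropyl)-2-methoxyphenoxy]propan-1-ol (4-O-demethyl target) | COc1cc(CCCO)ccc1O[C@H](C)[C@@H](O)c1cc(OC)c(O)c(OC)c1
A2 | alternative 1 | 4-{(2R)-2-[4-(3-hydroxypropyl)-2-methoxyphenoxy]propyl}-2,6-dimethoxyphenol | COc1cc(CCCO)ccc1O[C@H](C)Cc1cc(OC)c(O)c(OC)c1
A3 | alternative 1 | 4-{(2R)-2-[4-(3-hydroxypropyl)-2-methoxyphenoxy]propylidene}-2,6-dimethoxycyclohexa-2,5-dien-1-one (quinone methide) | COc1cc(CCCO)ccc1O[C@H](C)C=C1C=C(OC)C(=O)C(OC)=C1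
A4 | alternative 2 | tert-butyl{3-[3-methoxy-4-({(1S,2R)-1-(methoxymethoxy)-1-(3,4,5-trimethoxyphenyl)propan-2-yl}oxy)phenyl]propoxy}dimethylsilane | COc1cc(CCCO[Si](C)(C)C(C)(C)C)ccc1O[C@H](C)[C@@H](OCOC)c1cc(OC)c(OC)c(OC)c1
A5 | alternative 2 | (1S,2R)-1-(methoxymethoxy)-1-(3,4,5-trimethoxyphenyl)propan-2-ol | O[C@H](C)[C@@H](OCOC)c1cc(OC)c(OC)c(OC)c1
A6 | alternative 2 | [3-(4-bromo-3-methoxyphenyl)propoxy](tert-butyl)dimethylsilane | COc1cc(CCCO[Si](C)(C)C(C)(C)C)ccc1Br
A7 | alternative 3 | (1S,2R)-2-{4-[3-(tert-butyldimethylsilyloxy)propyl]-2-methoxyphenoxy}-1-(3,4,5-trimethoxyphenyl)propan-1-ol (identical with 15) | COc1cc(CCCO[Si](C)(C)C(C)(C)C)ccc1O[C@H](C)[C@@H](O)c1cc(OC)c(OC)c(OC)c1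
A8 | alternative 3 | (R)-2-{4-[3-(tert-butyldimethylsilyloxy)propyl]-2-methoxyphenoxy}propanal | COc1cc(CCCO[Si](C)(C)C(C)(C)C)ccc1O[C@H](C)C=O
A9 | alternative 3 | 3,4,5-trimethoxyphenyltitanium triisopropoxide | COc1cc(cc(OC)c1OC)[Ti](OC(C)C)(OC(C)C)OC(C)C
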